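## The problem

The target is a briarane diterpenoid: a cyclohexene (ring A, C1 and C10–C14) trans-fused through C1–C10 to a ten-membered carbocycle (ring B, C1–C10). Ring B holds a 5Z trisubstituted alkene and, across C7–C8, a γ-lactone (C7–O–C19–C17–C8). Eight stereocentres have to be set (quaternary C1, C2, C7, the tertiary carbinol C8, C9, C10, C14, C17), six of them contiguous from C7 to C2. C9 is allylic to C10 and can steer bond formation there, and C1 can steer C2. C8, once it is part of the lactone, lies between two look-alike ring arms (C7 and C17) and cannot be trusted to control C9, so C9 is best set before the lactone is closed. C17 is epimerisable, but its natural configuration (methyl trans to the C9 branch) should be the stable one. The fragile parts are the three acetates, the β-hydroxy γ-lactone (retro-aldol, dehydration, C17 epimerisation), the allylic C–O bonds at C7 and C9, and the Z alkene. The feature that invites a single ring-forming event is ring A: its C11=C12 alkene, C11 methyl, C14 acetoxy group and quaternary C1 next to the C2 oxygen are exactly the pattern of a [4+2] adduct of a 2-methyl-1,3-diene (C10–C13) with a Z β-acetoxy enone (C14=C1–C2=O), and the eight ring B atoms C2–C9 join the two.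

## Retrosynthesis

**C2 acetate.** Target 32 is traced to the C2 ketone 30 through alcohol 31. A ketone at C2 is what makes C1=C14 an electron-poor dienophile, so the C2 stereocentre is deferred to a late reduction controlled by the quaternary C1. The forward steps need hydride delivery to one face and acetylation that leaves the tertiary C8 hydroxyl alone.

**Rings A and B (key cut).** In 30 the bonds C1–C10 and C13–C14 are cut together, which opens both carbocycles and removes three stereocentres (C1, C10, C14), leaving triene 29. Cuts of ring B alone (C3–C4, C8–C9) leave ring A and its three centres to be made by an untethered reaction. Here the tether enforces regiochemistry and lets C9 choose the diene face. The forward reaction must close a ten-membered ring in the fused mode, through the transition state with the C2 carbonyl exo.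

**Dienophile.** The Z enol acetate of 29 comes from the β-keto aldehyde 27, and this from the 1,3-diol 26 by double oxidation. Formylating an ethyl ketone would not tell C1 from C3; the diol fixes the position of both oxygens. The diol is carried as the acetonide (25 and earlier) and is unmasked only after the diene and the C9 acetate are in place.

**Lactone C7–O bond.** Acetate 25 and lactone diol 24 are traced to the β,γ-epoxy tert-butyl ester 23. Aldol-type lactone constructions (C7–C8 or C8–C17) would have to control three centres in an open chain. The epoxide route takes C7 and C8 from alkene geometry, reagent control and a stereospecific inversion. The forward step needs clean backside opening at the allylic C7.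

**C9–C10 bond.** Carbinol 23 is cut into epoxy aldehyde 19 and dienyl iodide 22 (from but-1-en-3-yne 20). Making this bond before lactonisation matters: in 19 the epoxide differentiates the two faces of the aldehyde (Felkin–Anh), which the finished lactone would not.

**C7–C8 oxygens and the C7=C8 bond.** Aldehyde 19 comes from epoxy alcohol 18, and this from the (2E,4Z)-dienol 17 by Sharpless epoxidation, which touches only the allylic alcohol alkene. Dienol 17 comes from diester 16, which is cut at C7=C8 into enal 9 and phosphonate 14. The forward olefination must give the E alkene.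

**C17 and the chain.** Phosphonate 14 is cut at C8–C17 into triethyl phosphonoacetate 12 and lactate triflate 11 (from tert-butyl (R)-lactate 10), so C17 comes from the chiral pool by SN2 inversion. Enal 9 comes via 8, 7 and 6 from aldehyde 3 and propionimide 4 (C1–C2 bond), and 3 comes from neryl acetate 1 via epoxide 2. Neryl acetate 1 supplies the Z alkene. The aldol is run with an auxiliary only so that every intermediate is a single stereoisomer; both of its centres are erased in step 18.

## Roads not taken

**Alternative 1:** The cut is C8–C9. Low-valent titanium (TiCl3, Zn–Cu couple) would couple a C9 aldehyde with a C8 ketone on a chain that already carries ring A, giving the ring B diol A1.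
- Merits: pinacol closure of strained medium rings is proven, it creates both carbinol centres in one step, and ring A can come from an ordinary intermolecular cycloaddition. For the ring closure itself its precedent is better than that of the chosen plan.
- Weak points: C8 and C9 are both set inside the macrocyclic transition state with no clear control element. The α-silyloxy ketone and the acetates are exposed to a strong reductant, and over-reduction to the alkene is possible. After A1 the lactone is still missing (selective C9 acetylation, PMB removal, oxidation of C19, desilylation, lactonisation).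
- Against this the chosen plan sets two rings and three centres in one step with the lactone already in place, and needs two steps after the key step.

**Alternative 2:** The cut is the lactone C7–O bond. PhI(OAc)2 and I2 under light would turn a C19 primary amide into its amidyl radical, which abstracts the allylic H7 through a six-membered transition state; oxidation and closure by the amide oxygen then give lactone A2.
- Merits: it is very economical at the end, no β-hydroxy lactone has to be carried, and the C–H bond is well placed and weak. In late-stage step economy it beats the chosen plan.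
- Weak points: the C7 radical or cation is allylic and delocalised to C5, so Z/E scrambling and attack at C5 threaten. The C7 configuration rests on ring conformation alone. Other allylic hydrogens (C4, C13) and the electron-rich alkenes compete for the iodine reagents. Ring B must still be built by another method.
- The chosen plan makes C7–O early, with defined configuration, by a stereospecific epoxide opening.

**Alternative 3:** The cut is C3–C4. Cs2CO3 would deprotonate a β-keto sulfone at C3 and the carbanion would displace a primary allylic bromide at C4, closing ring B to sulfone A3.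
- Merits: macro-alkylation by soft sulfonyl carbanions is dependable, the Z alkene is preset, and the C3 centre is immaterial. In certainty of ring closure it is as good as or better than the chosen plan.
- Weak points: SN2' attack and O-alkylation compete. The three ring A centres must be set earlier without a tether. The sulfone has to be put in and taken out, and reductive desulfonylation endangers the allylic lactone C7–O bond. Four steps follow A3.
- The chosen plan sets against this fewer operations and intramolecular stereocontrol, at the price of an unproven ring closure. A ring-A-first route of this general kind is therefore kept as the fallback.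

Key step: step 20

Assumption: atoms carry briarane numbers throughout (C19 = lactone carbonyl, C18 = methyl on C17), and CIP descriptors given with briarane locants refer to that numbering.

## Steps

Step 1
Reactants: 1 neryl acetate
Product: 2 (2Z)-5-(3,3-dimethyloxiran-2-yl)-3-methylpent-2-en-1-yl acetate (racemic epoxide)
Conditions: m-CPBA (1.0 equiv), CH2Cl2, 0 °C
Reagents that add atoms: m-chloroperoxybenzoic acid, O=C(OO)c1cccc(Cl)c1
Why: Prilezhaev epoxidation; the distal trisubstituted alkene is more electron-rich than the one deactivated by the allylic acetate and reacts first, and the epoxide configuration is irrelevant because both carbons are cleaved next.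

Step 2
Reactants: 2 epoxide
Product: 3 (2Z)-3-methyl-6-oxohex-2-en-1-yl acetate
Conditions: H5IO6, THF–H2O, 0 °C
Reagents that add atoms: none
Why: Periodic acid hydrolyses the epoxide and cleaves the glycol (Malaprade cleavage) to the aldehyde and acetone; the Z alkene and the acetate are not touched.

Step 3
Reactants: 3 aldehyde; 4 (4S)-4-benzyl-3-propanoyl-1,3-oxazolidin-2-one
Product: 6 (2Z,6R,7S)-8-[(4S)-4-benzyl-2-oxo-1,3-oxazolidin-3-yl]-6-hydroxy-3,7-dimethyl-8-oxooct-2-en-1-yl acetate, via dibutylboron Z-enolate 5 (not isolated)
Conditions: Bu2BOTf, iPr2NEt, CH2Cl2, −78 → 0 °C; then H2O2, MeOH, pH 7 buffer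
Reagents that add atoms: none
Why: Evans syn aldol through the Zimmerman–Traxler chair of the Z boron enolate; the auxiliary fixes both new centres, which serve only to keep later intermediates single isomers and are erased in step 18.

Step 4
Reactants: 6 aldol adduct
Product: 7 (2R,3R,6Z)-2,6-dimethyloct-6-ene-1,3,8-triol
Conditions: LiBH4, MeOH (1 equiv), THF, 0 °C → rt
Reagents that add atoms: none
Why: Reductive cleavage of the imide to the primary alcohol, with reduction of the acetate in the same operation; the auxiliary is recovered.

Step 5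
Reactants: 7 triol
Product: 8 (2Z)-3-methyl-5-[(4R,5R)-2,2,5-trimethyl-1,3-dioxan-4-yl]pent-2-en-1-ol
Conditions: 2,2-dimethoxypropane, PPTS (cat.), acetone, rt
Reagents that add atoms: 2,2-dimethoxypropane, COC(C)(C)OC
Why: Thermodynamic acetalisation selects the 1,3-diol as the six-membered acetonide; a mixed ketal at the isolated allylic hydroxyl is lost on work-up.

Step 6
Reactants: 8 acetonide alcohol
Product: 9 (2Z)-3-methyl-5-[(4R,5R)-2,2,5-trimethyl-1,3-dioxan-4-yl]pent-2-enal
Conditions: MnO2 (excess), CH2Cl2, rt
Reagents that add atoms: none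
Why: Manganese dioxide oxidises only the allylic alcohol and is known to keep the Z geometry of neral-type enals under neutral conditions.

Step 7
Reactants: 10 tert-butyl (2R)-2-hydroxypropanoate
Product: 11 tert-butyl (2R)-2-{[(trifluoromethyl)sulfonyl]oxy}propanoate
Conditions: Tf2O, 2,6-lutidine, CH2Cl2, −78 → 0 °C
Reagents that add atoms: trifluoromethanesulfonic anhydride, O=S(=O)(OS(=O)(=O)C(F)(F)F)C(F)(F)F
Why: O-Sulfonylation does not touch the stereocentre; lactate triflates are configurationally stable and react by clean SN2 displacement.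

Step 8
Reactants: 12 triethyl phosphonoacetate; 11 lactate triflate
Product: 14 4-tert-butyl 1-ethyl (3S)-2-(diethoxyphosphoryl)-3-methylbutanedioate (both C2 epimers), via sodiated phosphonoacetate 13 (not isolated)
Conditions: NaH, THF, 0 °C; then 11, −20 °C → rt
Reagents that add atoms: none
Why: Alkylation of the soft phosphonoacetate carbanion by the secondary triflate is an SN2 reaction with inversion, so the (R)-lactate delivers the C17 configuration of the target; the centre formed at C8 becomes sp2 in step 9.

Step 9
Reactants: 14 phosphonate; 9 enal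
Product: 16 4-tert-butyl 1-ethyl (2E,3R)-3-methyl-2-{(2Z)-3-methyl-5-[(4R,5R)-2,2,5-trimethyl-1,3-dioxan-4-yl]pent-2-en-1-ylidene}butanedioate, via sodiated phosphonate 15 (not isolated)
Conditions: NaH, THF, 0 °C; then 9, 0 °C → rt
Reagents that add atoms: none
Why: Horner–Wadsworth–Emmons olefination; with an enal the α-branched phosphonate should place the ester trans to C6 (2E), the geometry that step 11 needs, and the preformed anion leaves no free base to epimerise C17 or isomerise the Z enal.

Step 10
Reactants: 16 diester
Product: 17 tert-butyl (2R,3E,5Z)-3-(hydroxymethyl)-2,6-dimethyl-8-[(4R,5R)-2,2,5-trimethyl-1,3-dioxan-4-yl]octa-3,5-dienoate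
Conditions: i-Bu2AlH (2.2 equiv), CH2Cl2, −78 °C
Reagents that add atoms: none
Why: The conjugated ethyl ester is reduced to the allylic alcohol at low temperature while the hindered tert-butyl ester is left.

Step 11
Reactants: 17 dienol
Product: 18 tert-butyl (2R)-2-[(2R,3R)-2-(hydroxymethyl)-3-{(1Z)-2-methyl-4-[(4R,5R)-2,2,5-trimethyl-1,3-dioxan-4-yl]but-1-en-1-yl}oxiran-2-yl]propanoate
Conditions: Ti(OiPr)4, D-(−)-diisopropyl tartrate, t-BuOOH, 4 Å MS, CH2Cl2, −20 °C
Reagents that add atoms: tert-butyl hydroperoxide, CC(C)(C)OO
Why: Sharpless asymmetric epoxidation acts only on the allylic alcohol alkene; the D-tartrate delivers oxygen to the face that gives the (2R,3R)-epoxide and with it the C8 oxygen of the target, and syn addition to the E alkene fixes C7 relative to C8.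

Step 12
Reactants: 18 epoxy alcohol
Product: 19 tert-butyl (2R)-2-[(2S,3R)-2-formyl-3-{(1Z)-2-methyl-4-[(4R,5R)-2,2,5-trimethyl-1,3-dioxan-4-yl]but-1-en-1-yl}oxiran-2-yl]propanoate
Conditions: SO3·pyridine, DMSO, iPr2NEt, CH2Cl2, 0 °C
Reagents that add atoms: none
Why: Parikh–Doering oxidation is non-acidic and spares the vinyl epoxide; the α-carbon is quaternary, so the aldehyde cannot epimerise.

Step 13
Reactants: 20 but-1-en-3-yne
Product: 22 (1E)-1-iodo-2-methylbuta-1,3-diene, via dienyl dimethylalane 21 (not isolated)
Conditions: Me3Al, (C5H5)2ZrCl2 (cat.), CH2Cl2, 0 °C → rt; then I2, THF, −30 °C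
Reagents that add atoms: trimethylaluminium, C[Al](C)C; iodine, II
Why: Negishi carboalumination adds methyl and aluminium syn across the alkyne with methyl on the internal carbon, and iodinolysis goes with retention, which gives the E iodide.

Step 14
Reactants: 19 epoxy aldehyde; 22 dienyl iodide
Product: 23 tert-butyl (2R)-2-[(2R,3R)-2-[(1S,2E)-1-hydroxy-3-methylpenta-2,4-dien-1-yl]-3-{(1Z)-2-methyl-4-[(4R,5R)-2,2,5-trimethyl-1,3-dioxan-4-yl]but-1-en-1-yl}oxiran-2-yl]propanoate
Conditions: CrCl2 (excess), NiCl2 (cat.), DMSO–THF, rt
Reagents that add atoms: none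
Why: Nozaki–Hiyama–Kishi coupling is selective for the aldehyde and keeps the alkene geometry; under non-chelating Felkin–Anh (or Cornforth) control the epoxide C–O bond lies anti to the incoming alkenylchromium, which passes the small tied-back epoxide CH (C7) and not the branched C17, and this gives the 9S carbinol.

Step 15
Reactants: 23 epoxy dienyl carbinol
Product: 24 (3R,4R,5S)-4-hydroxy-4-[(1S,2E)-1-hydroxy-3-methylpenta-2,4-dien-1-yl]-3-methyl-5-{(1Z)-2-methyl-4-[(4R,5R)-2,2,5-trimethyl-1,3-dioxan-4-yl]but-1-en-1-yl}oxolan-2-one
Conditions: (+)-camphor-10-sulfonic acid (cat.), CH2Cl2, 0 °C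
Reagents that add atoms: none
Why: Acid-promoted lactonisation of a β,γ-epoxy tert-butyl ester: the ester carbonyl opens the activated allylic carbon C7 from the back (inversion) and isobutene is lost, while the C8 oxygen stays as the tertiary alcohol; the result is the γ-lactone with C17 methyl, C8 hydroxyl and C7 alkenyl group all cis.

Step 16
Reactants: 24 lactone diol
Product: 25 (1S,2E)-1-[(2S,3R,4R)-3-hydroxy-4-methyl-2-{(1Z)-2-methyl-4-[(4R,5R)-2,2,5-trimethyl-1,3-dioxan-4-yl]but-1-en-1-yl}-5-oxooxolan-3-yl]-3-methylpenta-2,4-dien-1-yl acetate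
Conditions: Ac2O, Et3N, DMAP (cat.), CH2Cl2, 0 °C → rt
Reagents that add atoms: acetic anhydride, CC(=O)OC(C)=O
Why: DMAP-catalysed acetylation takes the secondary C9 alcohol; the flanked tertiary C8 hydroxyl does not react under these conditions.

Step 17
Reactants: 25 acetonide acetate
Product: 26 (1S,2E)-1-[(2S,3R,4R)-2-[(1Z,5R,6R)-5,7-dihydroxy-2,6-dimethylhept-1-en-1-yl]-3-hydroxy-4-methyl-5-oxooxolan-3-yl]-3-methylpenta-2,4-dien-1-yl acetate
Conditions: PPTS, MeOH, rt
Reagents that add atoms: none
Why: Acid-catalysed transketalisation to methanol removes the acetonide; this weak acid should not ionise the dienyl acetate or the allylic lactone C–O bond.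

Step 18
Reactants: 26 diol
Product: 27 (1S,2E)-1-[(2S,3R,4R)-3-hydroxy-2-[(1Z,6Z)-7-hydroxy-2,6-dimethyl-5-oxohepta-1,6-dien-1-yl]-4-methyl-5-oxooxolan-3-yl]-3-methylpenta-2,4-dien-1-yl acetate (enol form of the β-keto aldehyde)
Conditions: Dess–Martin periodinane (3 equiv), pyridine, CH2Cl2, 0 °C → rt
Reagents that add atoms: none
Why: Dess–Martin oxidation of both hydroxyls of a 1,3-diol gives the β-keto aldehyde, which rests as its hydrogen-bonded Z enol; the tertiary alcohol cannot be oxidised and the two auxiliary-derived centres disappear.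

Step 19
Reactants: 27 β-keto aldehyde
Product: 29 (1S,2E)-1-[(2S,3R,4R)-2-[(1Z,6Z)-7-acetoxy-2,6-dimethyl-5-oxohepta-1,6-dien-1-yl]-3-hydroxy-4-methyl-5-oxooxolan-3-yl]-3-methylpenta-2,4-dien-1-yl acetate, via sodium enolate 28 (not isolated)
Conditions: NaN(SiMe3)2 (1.0 equiv), THF–toluene, −78 °C; then AcCl, −78 °C
Reagents that add atoms: acetyl chloride, CC(=O)Cl
Why: O-Acylation of the chelated, U-shaped sodium enolate of a 1,3-dicarbonyl compound gives the Z enol ester, as is known for β-keto ester enolates; one equivalent of base removes only the acidic enol proton, and the unhindered aldehyde-derived oxygen is the one acylated.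

Step 20
Reactants: 29 triene (E diene, Z enol acetate)
Product: 30 (1R,7S,8S,9S,10S,14S,17R)-9,14-diacetoxy-8-hydroxy-2-oxobriara-5Z,11-dien-19,7-olide
Conditions: toluene (1 mM), BHT, 110–150 °C, sealed tube
Reagents that add atoms: none
Why: Proposed new method: a thermal, concerted, suprafacial [4+2] cycloaddition in which the diene C10=C11–C12=C13 adds across C1=C14 of the Z β-acetoxy enone and forms C1–C10 and C13–C14 together; the closest known reaction types are intramolecular Diels–Alder reactions of tethered trienes (which normally close five- to seven-membered rings) and transannular Diels–Alder reactions of macrocyclic trienes, and a direct fused closure onto a ten-membered ring has not been shown for this substrate class. Ring A is closed as a six-membered carbocycle by the cycloaddition itself, and ring B is closed in the fused mode through the same C1–C10 bond, the eight-atom tether C2–C9 joining the dienophile carbon C1 to the diene terminus C10. The C2 carbonyl polarises the dienophile so that C14 meets the unsubstituted diene terminus C13, which is also the only regiochemistry the tether allows. C14 is set relative to C1 by the Z geometry of the enol acetate (acetoxy cis to C2 on ring A). C10 is set relative to C1 by the transition state with the C2 carbonyl and tether exo, which gives the trans relation of C2 and C9 at the ring fusion, whereas the endo mode would demand a cis-fused bicyclo[8.4.0] array that the Z alkene and the lactone cannot span without transannular strain. The diene face is chosen by C9: allylic 1,3-strain with the C11 methyl holds H9 in the diene plane, C8 leaves from one face, and the C1–C10 bond forms on the other with a staggered, antiperiplanar C8–C9–C10–C1 arrangement. Five of the eight tether atoms (C2, C5, C6, C7, C8) are conformationally restricted, which lowers the entropic cost of the ten-membered ring; high dilution suppresses dimerisation, and Me2AlCl at low temperature is held in reserve as an activator of the enone.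

Step 21
Reactants: 30 C2 ketone
Product: 31 (1S,2S,7S,8S,9S,10S,14S,17R)-9,14-diacetoxy-2,8-dihydroxybriara-5Z,11-dien-19,7-olide
Conditions: NaBH4, CeCl3·7H2O, MeOH–THF, −40 → 0 °C
Reagents that add atoms: none
Why: Luche-type borohydride reduction touches only the ketone; hydride should attack C2 from the open peripheral face anti to the C15 methyl on the quaternary C1, which places the new hydroxyl cis to C15 (2S) as in the target.

Step 22
Reactants: 31 C2 alcohol
Product: 32 (1S,2S,7S,8S,9S,10S,14S,17R)-2,9,14-triacetoxy-8-hydroxybriara-5Z,11-dien-19,7-olide (CNP0187165.2)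
Conditions: Ac2O, DMAP, pyridine, CH2Cl2, rt
Reagents that add atoms: acetic anhydride, CC(=O)OC(C)=O
Why: DMAP-catalysed acetylation of the secondary C2 alcohol; the tertiary C8 hydroxyl is again spared.

## Compound list

1 | neryl acetate, (2Z)-3,7-dimethylocta-2,6-dien-1-yl acetate | CC(C)=CCC/C(C)=C\COC(C)=O | starting material
2 | (2Z)-5-(3,3-dimethyloxiran-2-yl)-3-methylpent-2-en-1-yl acetate (racemic epoxide) | CC1(C)OC1CC/C(C)=C\COC(C)=O | intermediate
3 | (2Z)-3-methyl-6-oxohex-2-en-1-yl acetate | O=CCC/C(C)=C\COC(C)=O | intermediate
4 | (4S)-4-benzyl-3-propanoyl-1,3-oxazolidin-2-one | CCC(=O)N1[C@@H](Cc2ccccc2)COC1=O | starting material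
5 | dibutylboron Z-enolate of 4 | C/C=C(\OB(CCCC)CCCC)N1[C@@H](Cc2ccccc2)COC1=O | intermediate (not isolated)
6 | (2Z,6R,7S)-8-[(4S)-4-benzyl-2-oxo-1,3-oxazolidin-3-yl]-6-hydroxy-3,7-dimethyl-8-oxooct-2-en-1-yl acetate | O=C1OC[C@H](Cc2ccccc2)N1C(=O)[C@@H](C)[C@H](O)CC/C(C)=C\COC(C)=O | intermediate
7 | (2R,3R,6Z)-2,6-dimethyloct-6-ene-1,3,8-triol | OC[C@@H](C)[C@H](O)CC/C(C)=C\CO | intermediate
8 | (2Z)-3-methyl-5-[(4R,5R)-2,2,5-trimethyl-1,3-dioxan-4-yl]pent-2-en-1-ol | O1C[C@@H](C)[C@H](OC1(C)C)CC/C(C)=C\CO | intermediate
9 | (2Z)-3-methyl-5-[(4R,5R)-2,2,5-trimethyl-1,3-dioxan-4-yl]pent-2-enal | O1C[C@@H](C)[C@H](OC1(C)C)CC/C(C)=C\C=O | intermediate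
10 | tert-butyl (2R)-2-hydroxypropanoate | C[C@@H](O)C(=O)OC(C)(C)C | starting material
11 | tert-butyl (2R)-2-{[(trifluoromethyl)sulfonyl]oxy}propanoate | C[C@@H](OS(=O)(=O)C(F)(F)F)C(=O)OC(C)(C)C | intermediate
12 | triethyl phosphonoacetate | CCOC(=O)CP(=O)(OCC)OCC | starting material
13 | sodium salt (carbanion) of 12 | [Na+].CCOC(=O)[CH-]P(=O)(OCC)OCC | intermediate (not isolated)
14 | 4-tert-butyl 1-ethyl (3S)-2-(diethoxyphosphoryl)-3-methylbutanedioate (both C2 epimers) | CCOC(=O)C([C@@H](C)C(=O)OC(C)(C)C)P(=O)(OCC)OCC | intermediate
15 | sodium salt (carbanion) of 14 | [Na+].CCOC(=O)[C-]([C@@H](C)C(=O)OC(C)(C)C)P(=O)(OCC)OCC | intermediate (not isolated)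
16 | 4-tert-butyl 1-ethyl (2E,3R)-3-methyl-2-{(2Z)-3-methyl-5-[(4R,5R)-2,2,5-trimethyl-1,3-dioxan-4-yl]pent-2-en-1-ylidene}butanedioate | O1C[C@@H](C)[C@H](OC1(C)C)CC/C(C)=C\C=C(/[C@@H](C)C(=O)OC(C)(C)C)C(=O)OCC | intermediate
17 | tert-butyl (2R,3E,5Z)-3-(hydroxymethyl)-2,6-dimethyl-8-[(4R,5R)-2,2,5-trimethyl-1,3-dioxan-4-yl]octa-3,5-dienoate | O1C[C@@H](C)[C@H](OC1(C)C)CC/C(C)=C\C=C(/[C@@H](C)C(=O)OC(C)(C)C)CO | intermediate
18 | tert-butyl (2R)-2-[(2R,3R)-2-(hydroxymethyl)-3-{(1Z)-2-methyl-4-[(4R,5R)-2,2,5-trimethyl-1,3-dioxan-4-yl]but-1-en-1-yl}oxiran-2-yl]propanoate | OC[C@@]1([C@@H](C)C(=O)OC(C)(C)C)O[C@@H]1/C=C(/C)CC[C@H]2OC(C)(C)OC[C@H]2C | intermediate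
19 | tert-butyl (2R)-2-[(2S,3R)-2-formyl-3-{(1Z)-2-methyl-4-[(4R,5R)-2,2,5-trimethyl-1,3-dioxan-4-yl]but-1-en-1-yl}oxiran-2-yl]propanoate | O=C[C@@]1([C@@H](C)C(=O)OC(C)(C)C)O[C@@H]1/C=C(/C)CC[C@H]2OC(C)(C)OC[C@H]2C | intermediate
20 | but-1-en-3-yne | C=CC#C | starting material
21 | dimethyl[(1E)-2-methylbuta-1,3-dien-1-yl]alane | C=C/C(C)=C/[Al](C)C | intermediate (not isolated)
22 | (1E)-1-iodo-2-methylbuta-1,3-diene | C=C/C(C)=C/I | intermediate
23 | tert-butyl (2R)-2-[(2R,3R)-2-[(1S,2E)-1-hydroxy-3-methylpenta-2,4-dien-1-yl]-3-{(1Z)-2-methyl-4-[(4R,5R)-2,2,5-trimethyl-1,3-dioxan-4-yl]but-1-en-1-yl}oxiran-2-yl]propanoate | C=C/C(C)=C/[C@H](O)[C@@]1([C@@H](C)C(=O)OC(C)(C)C)O[C@@H]1/C=C(/C)CC[C@H]2OC(C)(C)OC[C@H]2C | intermediate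
24 | (3R,4R,5S)-4-hydroxy-4-[(1S,2E)-1-hydroxy-3-methylpenta-2,4-dien-1-yl]-3-methyl-5-{(1Z)-2-methyl-4-[(4R,5R)-2,2,5-trimethyl-1,3-dioxan-4-yl]but-1-en-1-yl}oxolan-2-one | C=C/C(C)=C/[C@H](O)[C@@]1(O)[C@H](/C=C(/C)CC[C@H]2OC(C)(C)OC[C@H]2C)OC(=O)[C@@H]1C | intermediate
25 | (1S,2E)-1-[(2S,3R,4R)-3-hydroxy-4-methyl-2-{(1Z)-2-methyl-4-[(4R,5R)-2,2,5-trimethyl-1,3-dioxan-4-yl]but-1-en-1-yl}-5-oxooxolan-3-yl]-3-methylpenta-2,4-dien-1-yl acetate | C=C/C(C)=C/[C@H](OC(C)=O)[C@@]1(O)[C@H](/C=C(/C)CC[C@H]2OC(C)(C)OC[C@H]2C)OC(=O)[C@@H]1C | intermediate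
26 | (1S,2E)-1-[(2S,3R,4R)-2-[(1Z,5R,6R)-5,7-dihydroxy-2,6-dimethylhept-1-en-1-yl]-3-hydroxy-4-methyl-5-oxooxolan-3-yl]-3-methylpenta-2,4-dien-1-yl acetate | C=C/C(C)=C/[C@H](OC(C)=O)[C@@]1(O)[C@H](/C=C(/C)CC[C@@H](O)[C@H](C)CO)OC(=O)[C@@H]1C | intermediate
27 | (1S,2E)-1-[(2S,3R,4R)-3-hydroxy-2-[(1Z,6Z)-7-hydroxy-2,6-dimethyl-5-oxohepta-1,6-dien-1-yl]-4-methyl-5-oxooxolan-3-yl]-3-methylpenta-2,4-dien-1-yl acetate (Z enol of the β-keto aldehyde) | C=C/C(C)=C/[C@H](OC(C)=O)[C@@]1(O)[C@H](/C=C(/C)CCC(=O)/C(C)=C\O)OC(=O)[C@@H]1C | intermediate
28 | sodium enolate of 27 | C=C/C(C)=C/[C@H](OC(C)=O)[C@@]1(O)[C@H](/C=C(/C)CCC(=O)/C(C)=C\[O-])OC(=O)[C@@H]1C.[Na+] | intermediate (not isolated)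
29 | (1S,2E)-1-[(2S,3R,4R)-2-[(1Z,6Z)-7-acetoxy-2,6-dimethyl-5-oxohepta-1,6-dien-1-yl]-3-hydroxy-4-methyl-5-oxooxolan-3-yl]-3-methylpenta-2,4-dien-1-yl acetate | C=C/C(C)=C/[C@H](OC(C)=O)[C@@]1(O)[C@H](/C=C(/C)CCC(=O)/C(C)=C\OC(C)=O)OC(=O)[C@@H]1C | intermediate
30 | (1R,7S,8S,9S,10S,14S,17R)-9,14-diacetoxy-8-hydroxy-2-oxobriara-5Z,11-dien-19,7-olide | CC(=O)O[C@H]1CC=C(C)[C@@H]2[C@H](OC(C)=O)[C@@]3(O)[C@H](/C=C(/C)CCC(=O)[C@@]12C)OC(=O)[C@@H]3C | intermediate
31 | (1S,2S,7S,8S,9S,10S,14S,17R)-9,14-diacetoxy-2,8-dihydroxybriara-5Z,11-dien-19,7-olide | CC(=O)O[C@H]1CC=C(C)[C@@H]2[C@H](OC(C)=O)[C@@]3(O)[C@H](/C=C(/C)CC[C@H](O)[C@@]12C)OC(=O)[C@@H]3C | intermediate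
32 | (1S,2S,7S,8S,9S,10S,14S,17R)-2,9,14-triacetoxy-8-hydroxybriara-5Z,11-dien-19,7-olide (CNP0187165.2) | CC(=O)O[C@H]1CC=C(C)[C@@H]2[C@H](OC(C)=O)[C@@]3(O)[C@H](/C=C(/C)CC[C@H](OC(C)=O)[C@@]12C)OC(=O)[C@@H]3C | target

## Step count and least certain steps

Total: 22 steps. Longest linear sequence: 19 steps (steps 1–6, 9–12 and 14–22, from neryl acetate 1).

**Step 20 (key step, proposed new method).** The most likely failure is that the triene does not cyclise: the entropic and transannular cost of the ten-membered ring may let intermolecular cycloaddition, a thermal 1,3-acyloxy shift of the dienyl acetate or Z/E isomerisation of the enol acetate win. Cyclisation through the endo mode or on the other diene face is the second risk. The fallback sets out from phosphonate 14 and iodide 22 and comes back at 30; it makes ring A by an intermolecular Diels–Alder reaction and ring B by ring-closing metathesis, both known reaction types. Acrolein is carried through the operations of steps 9–12 and 14–16 to the vinyl lactone acetate F1. Its diene is combined under Me2AlCl catalysis with the dienophile (1Z)-2,6-dimethyl-3-oxohepta-1,6-dien-1-yl acetate F2 (made from 4-methylpent-4-enal by the aldol, reduction, oxidation and acetylation operations of steps 3, 4, 18 and 19) to give the cyclohexene F3. Ring-closing metathesis of the C7 vinyl and the isopropenyl group with the second-generation Grubbs catalyst then closes C5=C6 and gives 30. The price is the loss of tether control over diene face and exo/endo selectivity, and a demanding closure of a trisubstituted alkene in a ten-membered ring.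

**Step 9.** The α-branched phosphonate may give an E/Z mixture at C7=C8, and the Z isomer would lead to the wrong C7 configuration after epoxidation and inversion. The fallback sets out from triflate 11 and enal 9 and comes back at 16. Triflate 11 alkylates ethyl (triphenylphosphoranylidene)acetate (two equivalents, transylidation) to give the stabilised ylide F4, whose Wittig reaction with 9 gives 16; stabilised α-substituted ylides place the ester trans to the aldehyde residue more reliably.

**Step 14.** Facial selectivity at C9 may erode if chromium chelates the aldehyde and the epoxide oxygen, and halide may open the vinyl epoxide. The fallback sets out from the C9 epimer mixture of 23 and comes back at 23. Dess–Martin oxidation gives the epoxy dienone F5, and Zn(BH4)2 reduces it under chelation control; hydride then enters from the C7 side of the chelate, which leads to the same 9S carbinol as the Felkin addition.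

**Step 15.** Ionisation at the allylic C7 without backside participation would erode the C7 configuration or the Z alkene, and the acid may shift the acetonide onto the new C8/C9 diol or disturb the dienyl carbinol. The fallback sets out from epoxy alcohol 18 and comes back at 24; it lactonises before the diene is present. Camphorsulfonic acid converts 18 into the lactone diol F6, selective oxidation of the primary alcohol (TEMPO, PhI(OAc)2) gives the hydroxy aldehyde F7, and coupling with 22 as in step 14 gives 24 together with its C9 epimer. The epimers must then be separated, because the closed lactone no longer differentiates the aldehyde faces.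

**Step 21.** Hydride may approach the hindered C2 carbonyl from the wrong face or react so slowly that acetates are lost by methanolysis. The fallback sets out from 30 and comes back at 31. It replaces substrate control by reagent control: Corey–Bakshi–Shibata reduction with the (R)-2-methyl-oxazaborolidine catalyst and catecholborane at low temperature, which by the usual model (quaternary C1 as the large group) gives the 2S alcohol. It makes no new compound (F0).

## Further compounds

F1 | step 20 | vinyl lactone acetate, analogue of 25 with an ethenyl group at C7 | C=C/C(C)=C/[C@H](OC(C)=O)[C@@]1(O)[C@H](C=C)OC(=O)[C@@H]1C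
F2 | step 20 | (1Z)-2,6-dimethyl-3-oxohepta-1,6-dien-1-yl acetate | C=C(C)CCC(=O)/C(C)=C\OC(C)=O
F3 | step 20 | intermolecular Diels–Alder adduct, ring A with a 4-methylpent-4-enoyl group on C1 and the C7-vinyl lactone on C9 (5,6-seco-30) | CC(=O)O[C@H]1CC=C(C)[C@H]([C@H](OC(C)=O)[C@@]2(O)[C@H](C=C)OC(=O)[C@@H]2C)[C@@]1(C)C(=O)CCC(C)=C
F4 | step 9 | stabilised ylide, ethyl 4-tert-butoxy-3-methyl-4-oxo-2-(triphenylphosphoranylidene)butanoate with the C17 configuration of 14 | CCOC(=O)C([C@@H](C)C(=O)OC(C)(C)C)=P(c1ccccc1)(c1ccccc1)c1ccccc1
F5 | step 14 | epoxy dienone, the C9 ketone of 23 | C=C/C(C)=C/C(=O)[C@@]1([C@@H](C)C(=O)OC(C)(C)C)O[C@@H]1/C=C(/C)CC[C@H]2OC(C)(C)OC[C@H]2C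
F6 | step 15 | lactone diol with primary C9 alcohol (lactone of 18) | OC[C@@]1(O)[C@H](/C=C(/C)CC[C@H]2OC(C)(C)OC[C@H]2C)OC(=O)[C@@H]1C
F7 | step 15 | α-hydroxy aldehyde (C9 aldehyde of F6) | O=C[C@@]1(O)[C@H](/C=C(/C)CC[C@H]2OC(C)(C)OC[C@H]2C)OC(=O)[C@@H]1C
F0 | step 21 | none | none
A1 | alternative 1 | ring B C8,C9 diol from pinacol closure (C7 OTBS, C19 OPMB, C2 and C14 acetates) | CC(=O)O[C@H]1CC=C(C)[C@@H]2[C@H](O)[C@](O)([C@@H](C)COCc3ccc(OC)cc3)[C@@H](O[Si](C)(C)C(C)(C)C)/C=C(/C)CC[C@H](OC(C)=O)[C@@]12C
A2 | alternative 2 | target skeleton with lactone closed, C8 trimethylsilyl ether | CC(=O)O[C@H]1CC=C(C)[C@@H]2[C@H](OC(C)=O)[C@@]3(O[Si](C)(C)C)[C@H](/C=C(/C)CC[C@H](OC(C)=O)[C@@]12C)OC(=O)[C@@H]3C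
A3 | alternative 3 | ring B C2 ketone with C3 phenylsulfonyl group, C8 triethylsilyl ether | CC(=O)O[C@H]1CC=C(C)[C@@H]2[C@H](OC(C)=O)[C@@]3(O[Si](CC)(CC)CC)[C@H](/C=C(/C)C[C@@H](S(=O)(=O)c4ccccc4)C(=O)[C@@]12C)OC(=O)[C@@H]3C
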